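**Plan**

1. Numbering: O1, C2 (bears ring B, the 4-methoxyphenyl ring), C3, C4, C4a, C5 (OMe), C6 (prenyl), C7 (OMe), C8, C8a. Ring A is the benzo ring, ring C the dihydropyran ring.
2. Retrosynthesis: cut C6–prenyl (aryllithium from a C6 bromide), then C2–C3 of ring C together with a formyl helper on C3, then C3=C4 (Wittig), O1–C2 (benzyl ether) and C4–C4a (ortho-formylation), back to the symmetric 4-bromo-3,5-dimethoxyphenol.
3. Enabling feature: C2 carries H between O1 and ring B, so it is the CH2 of a 4-methoxybenzyl ether, a hydride donor that lies 1,5 to C4 across O1–C8a–C4a.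
4. Forward: ring A is present from the start with its pattern fixed by symmetry, ring B is joined by O-alkylation, and ring C closes by iminium-triggered 1,5-hydride transfer from C2 to C4 followed by C2–C3 bond formation. Decarbonylation and prenylation finish the route.
5. Stereochemistry: a chiral secondary amine sets C3 through its enamine, the trans ring closure relays this to C2 (S), and C3 is then erased; C2 is not touched afterwards.

Key step: step 5

Remark on the chemistry: compounds 1, 5, 7 and 14 are taken as commercial. The sense of induction in step 5 is assigned by analogy with enamine reactions of the same catalyst class; if it proved opposite, the mirror-image catalyst would be used.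

**Route**

Step 1
Reactants: 1 2-bromo-1,3-dimethoxybenzene
Product: 3 4-bromo-3,5-dimethoxyphenol, via aryl pinacol boronate 2 (not isolated)
Conditions: pinacolborane, [Ir(OMe)(cod)]2 (1.5 mol%), 4,4'-di-tert-butyl-2,2'-bipyridine (3 mol%), THF, 80 °C; evaporate; then KHSO5 (as Oxone, 2KHSO5·KHSO4·K2SO4), acetone/H2O, rt
Reagents that add atoms: potassium peroxymonosulfate, [K+].[O-]S(=O)(=O)OO (oxygen of the hydroxyl group)
Why: Iridium-catalysed aromatic C–H borylation is sterically governed and should take C5, the only C–H without an ortho substituent, and peroxymonosulfate oxidises the C–B bond to C–OH at the same carbon (one-pot C–H borylation/oxidation).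

Step 2
Reactants: 3 4-bromo-3,5-dimethoxyphenol
Product: 4 3-bromo-6-hydroxy-2,4-dimethoxybenzaldehyde
Conditions: MgCl2, Et3N, paraformaldehyde, MeCN, reflux; aq HCl work-up
Reagents that add atoms: paraformaldehyde (as formaldehyde), C=O
Why: Magnesium-mediated ortho-formylation of phenols (Casnati–Skattebøl): the magnesium phenoxide delivers formaldehyde to the ortho carbon and a second formaldehyde oxidises the benzylic alkoxide; the two ortho positions of 3 are equivalent by symmetry and the para position carries Br, so only one isomer can form.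

Step 3
Reactants: 4 3-bromo-6-hydroxy-2,4-dimethoxybenzaldehyde; 5 4-methoxybenzyl chloride
Product: 6 3-bromo-2,4-dimethoxy-6-[(4-methoxybenzyl)oxy]benzaldehyde
Conditions: K2CO3, DMF, 60 °C
Reagents that add atoms: none
Why: Williamson ether synthesis of the phenoxide with a reactive benzylic chloride; it installs O1–C2 together with ring B and the hydridic CH2 group at C2.

Step 4
Reactants: 6 3-bromo-2,4-dimethoxy-6-[(4-methoxybenzyl)oxy]benzaldehyde; 7 (triphenylphosphoranylidene)acetaldehyde
Product: 8 (2E)-3-{3-bromo-2,4-dimethoxy-6-[(4-methoxybenzyl)oxy]phenyl}prop-2-enal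
Conditions: 7 (1.3 equiv), toluene, 100 °C
Reagents that add atoms: none
Why: Wittig reaction of the stabilised formylmethylene ylide, which should give the (E)-enal and so place the acceptor carbon C4 in a 1,5 relation to the C2–H bonds.

Step 5
Reactants: 8 (2E)-3-{3-bromo-2,4-dimethoxy-6-[(4-methoxybenzyl)oxy]phenyl}prop-2-enal
Product: 12 (2S,3S)-6-bromo-5,7-dimethoxy-2-(4-methoxyphenyl)chromane-3-carbaldehyde, via iminium ion 9 (not isolated), via oxocarbenium enamine 10 (not isolated), via cyclised iminium ion 11 (not isolated)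
Conditions: (R)-2-{bis[3,5-bis(trifluoromethyl)phenyl][(trimethylsilyl)oxy]methyl}pyrrolidine (20 mol%), 2,4-dinitrobenzenesulfonic acid (20 mol%), ClCH2CH2Cl, 40 °C; chromatography (trans isomer)
Reagents that add atoms: none
Why: Proposed new method: condensation of 8 with the amine gives iminium ion 9, whose C4 takes the hydride of the C2–H bond (hydridic because C2 lies between O1 and the 4-methoxyphenyl ring) through a six-membered 1,5-transfer across C2–O1–C8a–C4a–C4; the oxocarbenium carbon C2 and the enamine carbon C3 of 10 then join to the C2–C3 bond (11) and hydrolysis returns the catalyst, so the step is a redox-neutral isomerisation of 8 without by-product. The closest known reaction types are the Lewis acid-catalysed 1,5-hydride shift/cyclisation of ortho-vinylaryl benzyl ethers carrying alkylidene malonate acceptors, which gives chroman-3,3-diesters, and the enantioselective amine-catalysed 1,5-hydride transfer/ring closure of ortho-(dialkylamino)cinnamaldehydes to tetrahydroquinoline-3-carbaldehydes; an aryl benzyl ether as hydride donor under iminium catalysis is the untested element. Ring C closes by attack of C3 on the endocyclic O1=C2 bond in the 6-endo-trig mode (6-(enolexo)-endo-trig with respect to the enamine), which is favoured. The bulky diaryl(silyloxy)methyl group of the catalyst shields one face of the (E)-enamine and so sets C3, and the (E)-oxocarbenium ion keeps ring B equatorial in a half-chair transition state with the C3 substituent equatorial as well, so the trans relation should carry the catalyst control over to C2 (2S). The step needs site selectivity between the two ether groups ortho to the side chain and a high trans preference, since a cis product would have the opposite configuration at C2: the 4-methoxyphenyl ring stabilises the cation only at C2 and not at the C5 methoxy carbon, the twist of the 2,6-disubstituted styrene uncouples ring A from the iminium acceptor, and any cis isomer is removed by chromatography before C3 is erased.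

Step 6
Reactants: 12 (2S,3S)-6-bromo-5,7-dimethoxy-2-(4-methoxyphenyl)chromane-3-carbaldehyde
Product: 13 (2S)-6-bromo-5,7-dimethoxy-2-(4-methoxyphenyl)chromane
Conditions: RhCl(PPh3)3 (1.1 equiv), toluene, 110 °C
Reagents that add atoms: none
Why: Tsuji–Wilkinson decarbonylation: oxidative addition of the formyl C–H bond to monovalent rhodium, carbonyl extrusion and C–H reductive elimination replace CHO by H, so C3 becomes CH2 while C2, which takes no part, keeps its (S) configuration.

Step 7
Reactants: 13 (2S)-6-bromo-5,7-dimethoxy-2-(4-methoxyphenyl)chromane; 14 1-bromo-3-methylbut-2-ene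
Product: 16 (2S)-5,7-dimethoxy-2-(4-methoxyphenyl)-6-(3-methylbut-2-en-1-yl)chromane, via aryllithium 15 (not isolated)
Conditions: n-BuLi, THF, −78 °C; then CuBr·SMe2 (10 mol%), 14, −78 → 0 °C
Reagents that add atoms: none
Why: Bromine–lithium exchange gives an aryllithium held by the two flanking methoxy groups, and copper-catalysed allylic substitution at the primary carbon of 14 (SN2 mode) should install the prenyl group at C6 without touching C2.

**Compound list**

1 | 2-bromo-1,3-dimethoxybenzene | COc1cccc(OC)c1Br | starting material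
2 | 2-(4-bromo-3,5-dimethoxyphenyl)-4,4,5,5-tetramethyl-1,3,2-dioxaborolane | COc1cc(B2OC(C)(C)C(C)(C)O2)cc(OC)c1Br | intermediate
3 | 4-bromo-3,5-dimethoxyphenol | COc1cc(O)cc(OC)c1Br | intermediate
4 | 3-bromo-6-hydroxy-2,4-dimethoxybenzaldehyde | COc1cc(O)c(C=O)c(OC)c1Br | intermediate
5 | 4-methoxybenzyl chloride | COc1ccc(CCl)cc1 | starting material
6 | 3-bromo-2,4-dimethoxy-6-[(4-methoxybenzyl)oxy]benzaldehyde | COc1ccc(COc2cc(OC)c(Br)c(OC)c2C=O)cc1 | intermediate
7 | (triphenylphosphoranylidene)acetaldehyde | O=CC=P(c1ccccc1)(c1ccccc1)c1ccccc1 | starting material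
8 | (2E)-3-{3-bromo-2,4-dimethoxy-6-[(4-methoxybenzyl)oxy]phenyl}prop-2-enal | COc1ccc(COc2cc(OC)c(Br)c(OC)c2/C=C/C=O)cc1 | intermediate
9 | iminium ion of 8 with the (R)-amine catalyst (cation; counter-ion 2,4-dinitrobenzenesulfonate) | C[Si](C)(C)OC(c1cc(cc(c1)C(F)(F)F)C(F)(F)F)(c1cc(cc(c1)C(F)(F)F)C(F)(F)F)[C@H]1CCC[N+]1=C/C=C/c1c(OCc2ccc(OC)cc2)cc(OC)c(Br)c1OC | intermediate
10 | oxocarbenium ion at C2 with (E)-enamine at C3, formed from 9 by 1,5-hydride transfer (cation) | C[Si](C)(C)OC(c1cc(cc(c1)C(F)(F)F)C(F)(F)F)(c1cc(cc(c1)C(F)(F)F)C(F)(F)F)[C@H]1CCCN1/C=C/Cc1c([O+]=Cc2ccc(OC)cc2)cc(OC)c(Br)c1OC | intermediate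
11 | trans ring-closed iminium ion, the catalyst-bound form of 12 (cation; C2 is S, same arrangement at C3 as in 12) | C[Si](C)(C)OC(c1cc(cc(c1)C(F)(F)F)C(F)(F)F)(c1cc(cc(c1)C(F)(F)F)C(F)(F)F)[C@H]1CCC[N+]1=C[C@H]1Cc2c(cc(OC)c(Br)c2OC)O[C@@H]1c1ccc(OC)cc1 | intermediate
12 | (2S,3S)-6-bromo-5,7-dimethoxy-2-(4-methoxyphenyl)chromane-3-carbaldehyde (2,3-trans) | COc1ccc([C@@H]2[C@@H](C=O)Cc3c(cc(OC)c(Br)c3OC)O2)cc1 | intermediate
13 | (2S)-6-bromo-5,7-dimethoxy-2-(4-methoxyphenyl)chromane | COc1ccc([C@@H]2CCc3c(cc(OC)c(Br)c3OC)O2)cc1 | intermediate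
14 | 1-bromo-3-methylbut-2-ene (prenyl bromide) | CC(C)=CCBr | starting material
15 | (2S)-5,7-dimethoxy-2-(4-methoxyphenyl)chroman-6-yllithium | COc1ccc([C@@H]2CCc3c(cc(OC)c([Li])c3OC)O2)cc1 | intermediate
16 | (2S)-5,7-dimethoxy-2-(4-methoxyphenyl)-6-(3-methylbut-2-en-1-yl)chromane | COc1ccc([C@@H]2CCc3c(cc(OC)c(CC=C(C)C)c3OC)O2)cc1 | target

**Count**

Total steps: 7. Longest linear sequence: 7 steps (1 → 16).

**Steps most likely to fail**

Step 5. The hydride transfer may be too slow on an iminium ion that is conjugated to an electron-rich ring, so that acid cleavage of the benzyl ether competes. The ring closure may also show a poor trans preference, which would lower the enantiomeric purity at C2 once C3 is erased. Reversible opening of the β-aryloxy aldehyde by retro-oxa-Michael reaction could erode it further. The fallback uses known chemistry, still forms C2–C3 by ring closure, and sets C2 by asymmetric hydrogenation. It sets out from 3. Allylation (allyl bromide, K2CO3, acetone) should give 2-bromo-1,3-dimethoxy-5-(prop-2-en-1-yloxy)benzene F1. Aromatic Claisen rearrangement (N,N-diethylaniline, 190 °C) can only give 4-bromo-3,5-dimethoxy-2-(prop-2-en-1-yl)phenol F2, since both ortho positions are equivalent. Acylation with 4-methoxybenzoyl chloride (Et3N, DMAP, CH2Cl2) leads to 4-bromo-3,5-dimethoxy-2-(prop-2-en-1-yl)phenyl 4-methoxybenzoate F3. Petasis methylenation (Cp2TiMe2, toluene, 80 °C) converts the ester into 2-bromo-1,3-dimethoxy-5-{[1-(4-methoxyphenyl)ethenyl]oxy}-4-(prop-2-en-1-yl)benzene F4. Ring-closing metathesis with second-generation Grubbs catalyst (toluene, 70 °C) forms the C2=C3 bond of 6-bromo-5,7-dimethoxy-2-(4-methoxyphenyl)-4H-chromene F5. Iridium-catalysed asymmetric hydrogenation of this 2-aryl-4H-chromene (H2, [Ir(cod)(L)][B(C6H3(CF3)2)4] with the enantiomer of a chiral phosphinooxazoline L that delivers the 2S product, CH2Cl2) returns to the route at 13.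

Step 6. The alkylrhodium intermediate may lose the β-aryloxy group with opening of ring C, or undergo β-hydride elimination to a chromene, and the aldehyde may open thermally by retro-oxa-Michael reaction before it is decarbonylated. The fallback replaces the organometallic step by a radical decarboxylation and sets out from 12. Pinnick oxidation (NaClO2, NaH2PO4, 2-methyl-2-butene, t-BuOH/H2O) should give (2S,3S)-6-bromo-5,7-dimethoxy-2-(4-methoxyphenyl)chromane-3-carboxylic acid F6. Coupling with N-hydroxyphthalimide (N,N'-diisopropylcarbodiimide, DMAP, CH2Cl2) gives the 1,3-dioxoisoindolin-2-yl ester of that acid F7. Reductive decarboxylation under visible light ([Ru(bpy)3]Cl2 catalyst, Hantzsch ester, blue light, CH2Cl2) replaces the carboxyl group by hydrogen through the C3 radical and comes back to the route at 13.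

Step 4. Olefination of the hindered, electron-rich 2,6-dialkoxybenzaldehyde may be sluggish, and the enal formed may react with a second ylide to a dienal. The fallback reaches the enal through the ester oxidation level and sets out from 6. Horner–Wadsworth–Emmons reaction (triethyl phosphonoacetate, NaH, THF) should give ethyl (2E)-3-{3-bromo-2,4-dimethoxy-6-[(4-methoxybenzyl)oxy]phenyl}prop-2-enoate F8. Reduction with i-Bu2AlH (CH2Cl2, −78 °C) gives (2E)-3-{3-bromo-2,4-dimethoxy-6-[(4-methoxybenzyl)oxy]phenyl}prop-2-en-1-ol F9. Allylic oxidation with MnO2 (CH2Cl2, rt) comes back to the route at 8.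

**Further compounds**

F1 | step 5 | 2-bromo-1,3-dimethoxy-5-(prop-2-en-1-yloxy)benzene | C=CCOc1cc(OC)c(Br)c(OC)c1
F2 | step 5 | 4-bromo-3,5-dimethoxy-2-(prop-2-en-1-yl)phenol | C=CCc1c(O)cc(OC)c(Br)c1OC
F3 | step 5 | 4-bromo-3,5-dimethoxy-2-(prop-2-en-1-yl)phenyl 4-methoxybenzoate | C=CCc1c(OC(=O)c2ccc(OC)cc2)cc(OC)c(Br)c1OC
F4 | step 5 | 2-bromo-1,3-dimethoxy-5-{[1-(4-methoxyphenyl)ethenyl]oxy}-4-(prop-2-en-1-yl)benzene | C=CCc1c(OC(=C)c2ccc(OC)cc2)cc(OC)c(Br)c1OC
F5 | step 5 | 6-bromo-5,7-dimethoxy-2-(4-methoxyphenyl)-4H-chromene | COc1ccc(C2=CCc3c(cc(OC)c(Br)c3OC)O2)cc1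
F6 | step 6 | (2S,3S)-6-bromo-5,7-dimethoxy-2-(4-methoxyphenyl)chromane-3-carboxylic acid | COc1ccc([C@@H]2[C@@H](C(=O)O)Cc3c(cc(OC)c(Br)c3OC)O2)cc1
F7 | step 6 | 1,3-dioxoisoindolin-2-yl (2S,3S)-6-bromo-5,7-dimethoxy-2-(4-methoxyphenyl)chromane-3-carboxylate | COc1ccc([C@@H]2[C@@H](C(=O)ON3C(=O)c4ccccc4C3=O)Cc3c(cc(OC)c(Br)c3OC)O2)cc1
F8 | step 4 | ethyl (2E)-3-{3-bromo-2,4-dimethoxy-6-[(4-methoxybenzyl)oxy]phenyl}prop-2-enoate | CCOC(=O)/C=C/c1c(OCc2ccc(OC)cc2)cc(OC)c(Br)c1OC
F9 | step 4 | (2E)-3-{3-bromo-2,4-dimethoxy-6-[(4-methoxybenzyl)oxy]phenyl}prop-2-en-1-ol | OC/C=C/c1c(OCc2ccc(OC)cc2)cc(OC)c(Br)c1OC
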